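**Plan**

1. Retrosynthesis (terpenoid carbons carry drimane numbers, C11 = benzylic carbon, C12 = methyl on C8; arene carbons are C1' on C11 to C6' bearing the sulfate): cut the sulfate O–S bond and the formyl C–C5' bond, then the C8–C9 bond of ring B, then C11–C1' and C10–C9. This leaves (S)-α-ionone (ring A, C5–C8, C12), a silylethynyl sulfone (C9, C11) and benzene-1,2,4-triol.
2. Enabling feature: C9 is an sp2 ring atom holding two ring bonds (to C8 and C10) and the exocyclic C11H–aryl unit. This R2C=CH–Ar pattern is what a boron-to-carbon 1,2-shift followed by boron/iodine elimination delivers. With boron placed between C8 and C9, ring B exists first as a seven-membered borepane (B, C8, C7, C6, C5, C10, C9) and is reached by ring contraction with loss of boron.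
3. Forward order: ring A is bought with α-ionone; the C8 boronate is made on the side chain; C9 and the C10 quaternary centre come from alkynylation of the ring alkene; the arene is joined at C11; cyclic hydroboration closes the borepane; the iodine-triggered shift contracts it to ring B; formylation, MOM removal and sulfation finish.
4. Stereochemistry: C5 from (S)-α-ionone; C8 from a catalyst-controlled hydrogenation of an alkenyl boronate, carried into ring B with retention; C10 from radical attack anti to the C5 side chain; the E alkene from syn hydroboration followed by anti addition and anti elimination.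

Key step: step 11

Assumption: (S)-α-ionone of high enantiomeric purity is taken as a purchasable starting material.

**Route**

Step 1
Reactants: 1 (S)-α-ionone
Product: 2 (S)-dihydro-α-ionone
Conditions: Cu(OAc)2·H2O (3 mol %), 1,2-bis(diphenylphosphino)benzene (3 mol %), (EtO)2MeSiH, t-BuOH, toluene, rt
Reagents that add atoms: none
Why: Copper hydride 1,4-reduction of the enone should reduce only the conjugated C6=C7 bond and leave the trisubstituted ring alkene and the C5 stereocentre alone.

Step 2
Reactants: 2 (S)-dihydro-α-ionone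
Product: 4 alkenyl triflate (terminal enol triflate of the methyl ketone), via lithium enolate 3 (not isolated)
Conditions: LiN(i-Pr)2, THF, −78 °C; N-(5-chloropyridin-2-yl)bis(trifluoromethanesulfonyl)imide, −78 °C to 0 °C
Reagents that add atoms: N-(5-chloropyridin-2-yl)bis(trifluoromethanesulfonyl)imide, FC(F)(F)S(=O)(=O)N(c1ccc(Cl)cn1)S(=O)(=O)C(F)(F)F
Why: Kinetic deprotonation of the methyl ketone at the methyl group followed by O-sulfonylation of the enolate (enol triflate formation) should give the less substituted alkenyl triflate.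

Step 3
Reactants: 4 alkenyl triflate
Product: 5 alkenyl boronate (1,1-disubstituted alkenyl pinacol boronate, boron on C8)
Conditions: PdCl2(PPh3)2 (3 mol %), PPh3 (6 mol %), B2pin2, KOPh, toluene, 50 °C
Reagents that add atoms: bis(pinacolato)diboron, CC1(C)OB(OC1(C)C)B1OC(C)(C)C(C)(C)O1
Why: Miyaura borylation of an alkenyl triflate replaces the triflate by the pinacol boronate without touching the ring alkene.

Step 4
Reactants: 5 alkenyl boronate
Product: 6 secondary boronate (8S)
Conditions: [Rh(nbd)2]BF4 (3 mol %), Walphos ligand C46H32F12FeP2 (the antipode that gives 8S), H2 (10 bar), ClCH2CH2Cl, rt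
Reagents that add atoms: none
Why: Rhodium-catalysed asymmetric hydrogenation of the 1,1-disubstituted alkenyl boronate sets C8 under catalyst control, and the unfunctionalised trisubstituted ring alkene should not be reduced by this catalyst.

Step 5
Reactants: 6 secondary boronate (8S); 7 silylethynyl sulfone
Product: 8 silyl alkyne (C10 quaternary, saturated ring A)
Conditions: Fe(acac)3 (30 mol %), PhSiH3, EtOH, 60 °C
Reagents that add atoms: none
Why: Markovnikov hydrogen-atom transfer from the hydride made from Fe(acac)3 and PhSiH3 to C1 gives the tertiary C10 radical, which adds to the sulfonyl-bearing alkyne carbon of 7 and expels the sulfonyl radical (radical alkynylation); attack anti to the C5 side chain and to the axial C4 methyl group should place C9 trans to C6.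

Step 6
Reactants: 8 silyl alkyne
Product: 9 terminal alkyne
Conditions: K2CO3 (0.2 equiv), MeOH, rt
Reagents that add atoms: none
Why: Methanolysis of the C(sp)–Si bond frees the alkyne while the alkyl pinacol boronate and the stereocentres stay untouched.

Step 7
Reactants: 10 benzene-1,2,4-triol
Product: 11 tris-MOM ether
Conditions: MOMCl, i-Pr2NEt, CH2Cl2, 0 °C to rt, N2
Reagents that add atoms: chloromethyl methyl ether, COCCl
Why: O-Alkylation of the three phenols gives ethers that survive hydride, borane and organolithium steps and later direct the ortho-lithiation.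

Step 8
Reactants: 11 tris-MOM ether
Product: 12 aryl iodide
Conditions: N-iodosuccinimide, MeCN, 0 °C to rt, dark
Reagents that add atoms: N-iodosuccinimide, O=C1CCC(=O)N1I
Why: Electrophilic aromatic iodination should go to the only position that is ortho to one OMOM group and para to another, which becomes C1'.

Step 9
Reactants: 9 terminal alkyne; 12 aryl iodide
Product: 13 aryl alkyne
Conditions: PdCl2(PPh3)2 (3 mol %), CuI (5 mol %), Et3N, THF, 50 °C
Reagents that add atoms: none
Why: Sonogashira coupling joins C11 to C1'; the secondary alkyl boronate and the MOM ethers are inert under these conditions.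

Step 10
Reactants: 13 aryl alkyne
Product: 17 borepane methyl borinate, via lithium trihydroborate 14 (not isolated), via monoalkylborane 15 (not isolated), via cyclic hydridoborane 16 (not isolated)
Conditions: LiAlH4 (1.0 equiv), Et2O/pentane, 0 °C, alkoxyalane filtered off; MeI (1.0 equiv), 0 °C; dilution with THF to 0.005 mol/L, rt; MeOH; volatiles removed under argon, used crude
Reagents that add atoms: methanol, CO
Why: Reduction of the boronic ester to the borohydride and hydride abstraction give the monoalkylborane, whose intramolecular syn hydroboration can only place boron on C9 (the other regiochemistry would put an E double bond inside an eight-membered ring), so the seven-membered borepane should form with boron cis to H-11, and methanol caps boron as the borinate.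

Step 11
Reactants: 17 borepane methyl borinate
Product: 20 tris-MOM styrene (ring B closed, E alkene), via sodium dimethoxyborate 18 (not isolated), via iodo boronate 19 (not isolated)
Conditions: NaOMe (3 equiv), THF/MeOH, −78 °C; I2 (1.1 equiv) in THF, −78 °C to 0 °C; aq Na2S2O3
Reagents that add atoms: none
Why: Proposed new method: methoxide turns 17 into the tetracoordinate borate 18; iodine attacks the C9=C11 bond at C11 and, anti to it, the only carbon ligand on boron (C8) shifts from boron to C9, so the borepane (B, C8, C7, C6, C5, C10, C9) contracts to the six-membered ring B with boron now exocyclic (19), and methoxide then triggers anti elimination of boron and iodine to give the C9=C11 bond. The closest known reactions are the Zweifel olefination of secondary boronic esters with α-substituted alkenyl metals (same 1,2-metallate shift and anti deiodoboration) and the electrophile-induced ring-contracting 1,2-metallate rearrangements of cyclic alkenyl boronate complexes; new here is that both B–C bonds lie in one ring, so the shift itself makes the carbocycle. Ring B closes by this 1,2-shift, which forms the C8–C9 bond across boron as a ring contraction from seven to six members and not as a direct cyclisation. No new stereocentre remains: C8 is carried over with retention, and syn hydroboration (boron cis to H-11) followed by anti addition and anti elimination places C8 cis to the aryl group, which is the E alkene. The step needs iodine to react at the borate alkene and not at the tris-alkoxyarene, and carbon to migrate and not methoxide; the borate makes the alkene by far the most nucleophilic site at −78 °C and alkoxide ligands do not migrate. Should the benzylic iodide ionise, elimination should still lead to the same E isomer, in which the aryl group avoids the quaternary C10.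

Step 12
Reactants: 20 tris-MOM styrene
Product: 23 tris-MOM aldehyde, via aryllithium 21 (not isolated), via lithium aminoalkoxide 22 (not isolated)
Conditions: n-BuLi, TMEDA, THF, −20 °C; DMF, −78 °C to rt; H2O
Reagents that add atoms: N,N-dimethylformamide, CN(C)C=O
Why: Directed ortho-metalation between the two flanking OMOM groups (on C4' and C6') gives the C5' aryllithium, and formylation with DMF installs the aldehyde.

Step 13
Reactants: 23 tris-MOM aldehyde
Product: 24 triol aldehyde
Conditions: HCl (1.5 mol/L in MeOH), THF, 0 °C to rt, argon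
Reagents that add atoms: none
Why: Acid-catalysed acetal exchange with methanol removes the three MOM groups (the two next to the formyl group are activated by chelation) at a temperature meant to spare the acid-sensitive styrene.

Step 14
Reactants: 24 triol aldehyde
Product: 27 target, via catechol phenylboronate 25 (not isolated), via pyridinium sulfate 26 (not isolated)
Conditions: PhB(OH)2 (1.1 equiv), 4 Å molecular sieves, THF, rt; SO3·pyridine (4 equiv), pyridine, 40 °C; aq NaHCO3, C18 chromatography; Dowex 50W (H+ form), 0 °C
Reagents that add atoms: sulfur trioxide pyridine complex, [O-]S(=O)(=O)[n+]1ccccc1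
Why: Phenylboronic acid ties up the O3'/O4' catechol as a cyclic boronate so that O-sulfation with SO3·pyridine can occur only at the remaining C6' phenol, and aqueous work-up hydrolyses the boronate.

**Compound list**

1 | (S)-α-ionone: (3E)-4-[(1S)-2,6,6-trimethylcyclohex-2-en-1-yl]but-3-en-2-one | CC(=O)/C=C/[C@@H]1C(C)=CCCC1(C)C | starting material
2 | (S)-dihydro-α-ionone: 4-[(1S)-2,6,6-trimethylcyclohex-2-en-1-yl]butan-2-one | CC(=O)CC[C@@H]1C(C)=CCCC1(C)C | intermediate
3 | lithium enolate: lithium 4-[(1S)-2,6,6-trimethylcyclohex-2-en-1-yl]but-1-en-2-olate | [Li+].[O-]C(=C)CC[C@@H]1C(C)=CCCC1(C)C | intermediate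
4 | alkenyl triflate: 4-[(1S)-2,6,6-trimethylcyclohex-2-en-1-yl]but-1-en-2-yl trifluoromethanesulfonate | C=C(OS(=O)(=O)C(F)(F)F)CC[C@@H]1C(C)=CCCC1(C)C | intermediate
5 | alkenyl boronate: 4,4,5,5-tetramethyl-2-{4-[(1S)-2,6,6-trimethylcyclohex-2-en-1-yl]but-1-en-2-yl}-1,3,2-dioxaborolane | C=C(B1OC(C)(C)C(C)(C)O1)CC[C@@H]2C(C)=CCCC2(C)C | intermediate
6 | secondary boronate (8S): 4,4,5,5-tetramethyl-2-{(2S)-4-[(1S)-2,6,6-trimethylcyclohex-2-en-1-yl]butan-2-yl}-1,3,2-dioxaborolane | C[C@H](B1OC(C)(C)C(C)(C)O1)CC[C@@H]2C(C)=CCCC2(C)C | intermediate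
7 | silylethynyl sulfone: trimethyl{[(4-methylphenyl)sulfonyl]ethynyl}silane | Cc1ccc(cc1)S(=O)(=O)C#C[Si](C)(C)C | starting material
8 | silyl alkyne: trimethyl({(1S,2S)-1,3,3-trimethyl-2-[(3S)-3-(4,4,5,5-tetramethyl-1,3,2-dioxaborolan-2-yl)butyl]cyclohexyl}ethynyl)silane | C[C@H](B1OC(C)(C)C(C)(C)O1)CC[C@H]2C(C)(C)CCC[C@]2(C)C#C[Si](C)(C)C | intermediate
9 | terminal alkyne: 2-{(2S)-4-[(1S,2S)-2-ethynyl-2,6,6-trimethylcyclohexyl]butan-2-yl}-4,4,5,5-tetramethyl-1,3,2-dioxaborolane | C[C@H](B1OC(C)(C)C(C)(C)O1)CC[C@H]2C(C)(C)CCC[C@]2(C)C#C | intermediate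
10 | benzene-1,2,4-triol | Oc1ccc(O)c(O)c1 | starting material
11 | tris-MOM ether: 1,2,4-tris(methoxymethoxy)benzene | COCOc1ccc(OCOC)c(OCOC)c1 | intermediate
12 | aryl iodide: 1-iodo-2,4,5-tris(methoxymethoxy)benzene | COCOc1cc(OCOC)c(OCOC)cc1I | intermediate
13 | aryl alkyne: 4,4,5,5-tetramethyl-2-{(2S)-4-[(1S,2S)-2,6,6-trimethyl-2-{[2,4,5-tris(methoxymethoxy)phenyl]ethynyl}cyclohexyl]butan-2-yl}-1,3,2-dioxaborolane | C[C@H](B1OC(C)(C)C(C)(C)O1)CC[C@H]2C(C)(C)CCC[C@]2(C)C#Cc3cc(OCOC)c(OCOC)cc3OCOC | intermediate
14 | lithium trihydroborate: 13 with BH3(−) Li(+) on C8 in place of the pinacol boronate | [Li+].C[C@H]([BH3-])CC[C@H]1C(C)(C)CCC[C@]1(C)C#Cc1cc(OCOC)c(OCOC)cc1OCOC | intermediate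
15 | monoalkylborane: 13 with BH2 on C8 in place of the pinacol boronate | C[C@H]([BH2])CC[C@H]1C(C)(C)CCC[C@]1(C)C#Cc1cc(OCOC)c(OCOC)cc1OCOC | intermediate
16 | cyclic hydridoborane: borepane ring (B, C8, C7, C6, C5, C10, C9) trans-fused to ring A, B–H, 8S methyl, exocyclic (Z)-C9=C11H–aryl with the aryl group cis to C10, aryl = 2,4,5-tris(methoxymethoxy)phenyl | C[C@H]1CC[C@H]2C(C)(C)CCC[C@]2(C)/C(=C\c3cc(OCOC)c(OCOC)cc3OCOC)[BH]1 | intermediate
17 | borepane methyl borinate: as 16 with B–OMe in place of B–H | C[C@H]1CC[C@H]2C(C)(C)CCC[C@]2(C)/C(=C\c3cc(OCOC)c(OCOC)cc3OCOC)B1OC | intermediate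
18 | sodium dimethoxyborate: 17 with a second methoxide on boron, sodium salt | [Na+].C[C@H]1CC[C@H]2C(C)(C)CCC[C@]2(C)/C(=C\c3cc(OCOC)c(OCOC)cc3OCOC)[B-]1(OC)OC | intermediate
19 | iodo boronate: trans-decalin with ring B closed, C9 bearing B(OMe)2 and the C11H(I)–aryl group, the C8–C9 and C11–I bonds anti (drawn for boron equatorial) | C[C@H]1CC[C@H]2C(C)(C)CCC[C@]2(C)[C@]1(B(OC)OC)[C@H](I)c3cc(OCOC)c(OCOC)cc3OCOC | intermediate
20 | tris-MOM styrene: 1-{(E)-[(2S,4aS,8aS)-2,5,5,8a-tetramethyloctahydronaphthalen-1(2H)-ylidene]methyl}-2,4,5-tris(methoxymethoxy)benzene | C[C@H]1CC[C@H]2C(C)(C)CCC[C@]2(C)/C1=C/c1cc(OCOC)c(OCOC)cc1OCOC | intermediate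
21 | aryllithium: 20 lithiated at C5', between the OMOM groups on C4' and C6' | C[C@H]1CC[C@H]2C(C)(C)CCC[C@]2(C)/C1=C/c1cc(OCOC)c(OCOC)c([Li])c1OCOC | intermediate
22 | lithium aminoalkoxide: adduct of 21 and DMF, C5'–CH(OLi)NMe2, both epimers at the new carbon | [Li+].C[C@H]1CC[C@H]2C(C)(C)CCC[C@]2(C)/C1=C/c1cc(OCOC)c(OCOC)c(C([O-])N(C)C)c1OCOC | intermediate
23 | tris-MOM aldehyde: 2,3,6-tris(methoxymethoxy)-5-{(E)-[(2S,4aS,8aS)-2,5,5,8a-tetramethyloctahydronaphthalen-1(2H)-ylidene]methyl}benzaldehyde | C[C@H]1CC[C@H]2C(C)(C)CCC[C@]2(C)/C1=C/c1cc(OCOC)c(OCOC)c(C=O)c1OCOC | intermediate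
24 | triol aldehyde: 2,3,6-trihydroxy-5-{(E)-[(2S,4aS,8aS)-2,5,5,8a-tetramethyloctahydronaphthalen-1(2H)-ylidene]methyl}benzaldehyde | C[C@H]1CC[C@H]2C(C)(C)CCC[C@]2(C)/C1=C/c1cc(O)c(O)c(C=O)c1O | intermediate
25 | catechol phenylboronate: 24 with O3' and O4' joined through B–Ph (2-phenyl-1,3,2-benzodioxaborole), C6'–OH free | C[C@H]1CC[C@H]2C(C)(C)CCC[C@]2(C)/C1=C/c1cc3OB(c4ccccc4)Oc3c(C=O)c1O | intermediate
26 | pyridinium sulfate: pyridinium salt of the C6' O-sulfate of 25 | C[C@H]1CC[C@H]2C(C)(C)CCC[C@]2(C)/C1=C/c1cc3OB(c4ccccc4)Oc3c(C=O)c1OS(=O)(=O)[O-].c1cc[nH+]cc1 | intermediate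
27 | target: 2-formyl-3,4-dihydroxy-6-{(E)-[(2S,4aS,8aS)-2,5,5,8a-tetramethyloctahydronaphthalen-1(2H)-ylidene]methyl}phenyl hydrogen sulfate | C[C@H]1CC[C@H]2C(C)(C)CCC[C@]2(C)/C1=C/c1cc(O)c(O)c(C=O)c1OS(=O)(=O)O | target

**Summary**

Total step count: 14.
Longest linear sequence: 12 steps (1 → 2 → 4 → 5 → 6 → 8 → 9 → 13 → 17 → 20 → 23 → 24 → 27); the arene branch (10 → 11 → 12) has 2 steps.

**Steps most likely to fail**

1. Step 11 (proposed new method). The shift of C8 from boron to C9 may be too slow next to the quaternary C10, so that iodine is consumed by iodination of the electron-rich arene or the alkenyl group is lost from boron by protonolysis. The fallback uses known reactions only, still makes ring B from a seven-membered ring, sets out from 9 and comes back to the route at 20. Semi-hydrogenation of 9 (H2, Pd/CaCO3 poisoned with Pb(OAc)2, quinoline) should give the vinyl boronate F1. Zweifel vinylation of the secondary boronic ester (vinylmagnesium bromide, then I2 and NaOMe, retention at C8) should give the diene F2. Ring-closing metathesis (second-generation Grubbs catalyst, CH2Cl2, 40 °C) should give the trans-fused cycloheptene F3, and m-CPBA the epoxide F4. MgBr2·OEt2 then contracts the seven-membered ring to ring B by a Meinwald-type rearrangement through the bromohydrin, in which a ring bond migrates, and gives the aldehyde F5. The aryllithium F6, made from 12 with n-BuLi in THF at −78 °C, adds to F5 to give the benzylic alcohol F7. MsCl/Et3N dehydrates F7 to the more stable E styrene 20.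

2. Step 10. The difunctional monoalkylborane 15 may hydroborate between molecules, or twice, before it closes the seven-membered ring at the hindered alkyne carbon C9. In the fallback a monofunctional and more Lewis-acidic alkyl(chloro)borane closes the ring in place of the dihydridoborane; it sets out from 13, reduced to 14 as in step 10, and comes back at 17. Anhydrous HCl (2 equiv, Et2O, −78 °C) should convert 14 into the alkylchloroborane F8, which has only one B–H bond. Under high dilution in CH2Cl2 this should close to the cyclic chloroborane F9, and MeOH/Et3N converts F9 into 17.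

3. Step 14. The transient boronate may be cleaved or may form incompletely under SO3·pyridine, which would lead to sulfation at O3' or O4' or to several sulfations. In the fallback an isolable cyclic carbonate replaces the transient boronate; it sets out from 24 and comes back at 27. 1,1'-Carbonyldiimidazole (1 equiv, THF, 0 °C) should give the catechol carbonate F10, and SO3·pyridine in pyridine the carbonate sulfate F11 as its pyridinium salt. Dilute aqueous NaHCO3 in MeOH then removes the carbonate, and cation exchange (Dowex 50W, H+ form) gives 27.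

**Further compounds**

F1 | step 11 | vinyl boronate: 9 with the ethynyl group on C10 reduced to ethenyl | C[C@H](B1OC(C)(C)C(C)(C)O1)CC[C@H]2C(C)(C)CCC[C@]2(C)C=C
F2 | step 11 | diene: F1 with an ethenyl group on C8 in place of the boronate (retention) | C[C@H](C=C)CC[C@H]1C(C)(C)CCC[C@]1(C)C=C
F3 | step 11 | cycloheptene: trans-fused seven-membered ring C5, C6, C7, C8, CH=CH, C10 on ring A | C[C@H]1CC[C@H]2C(C)(C)CCC[C@]2(C)C=C1
F4 | step 11 | epoxide: epoxide of the cycloheptene F3 (epoxide face not defined) | C[C@H]1CC[C@H]2C(C)(C)CCC[C@]2(C)C3OC31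
F5 | step 11 | aldehyde: trans-decalin with ring B closed, C9–H bearing the formyl carbon C11 (C9 epimers), 8S methyl | C[C@H]1CC[C@H]2C(C)(C)CCC[C@]2(C)C1C=O
F6 | step 11 | aryllithium: [2,4,5-tris(methoxymethoxy)phenyl]lithium | [Li]c1cc(OCOC)c(OCOC)cc1OCOC
F7 | step 11 | benzylic alcohol: adduct of F6 and F5 at C11 (carbinol and C9 epimers) | C[C@H]1CC[C@H]2C(C)(C)CCC[C@]2(C)C1C(O)c1cc(OCOC)c(OCOC)cc1OCOC
F8 | step 10 | alkylchloroborane: 13 with BHCl on C8 in place of the pinacol boronate | C[C@H]([BH]Cl)CC[C@H]1C(C)(C)CCC[C@]1(C)C#Cc1cc(OCOC)c(OCOC)cc1OCOC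
F9 | step 10 | cyclic chloroborane: as 17 with B–Cl in place of B–OMe | C[C@H]1CC[C@H]2C(C)(C)CCC[C@]2(C)/C(=C\c3cc(OCOC)c(OCOC)cc3OCOC)B1Cl
F10 | step 14 | catechol carbonate: 24 with O3' and O4' joined as a cyclic carbonate, C6'–OH free | C[C@H]1CC[C@H]2C(C)(C)CCC[C@]2(C)/C1=C/c1cc3OC(=O)Oc3c(C=O)c1O
F11 | step 14 | carbonate sulfate: pyridinium salt of the C6' O-sulfate of F10 | C[C@H]1CC[C@H]2C(C)(C)CCC[C@]2(C)/C1=C/c1cc3OC(=O)Oc3c(C=O)c1OS(=O)(=O)[O-].c1cc[nH+]cc1
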